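**Strategy.** The route rests on cutting the O1–C8a bond of ring C. Because O5 and O8 are para on ring A, ring A can be raised to a 1,4-benzoquinone in which C8a is the only hydrogen-bearing carbon and lies β to both the C5 and the C4 carbonyl groups. An acylquinone that already carries the whole 1,3-diketone side chain should close through its enol oxygen onto C8a and aromatize, which builds ring C and sets O8 as a phenol in one redox-neutral operation. The quinone is unmasked from a para-methoxyphenol with PhI(OAc)2; afterwards the chelated 5-OH and the free 8-OH are told apart by the order of alkylation.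

Key step: step 4

Remark on locants: flavone locants are used for ring A throughout, also in the open-chain intermediates (acyl-bearing carbon C4a, hydrogen-bearing carbon C8a, oxygens O5 to O8 in order around the ring). The 1,3-diketones are drawn in the diketo form but should exist mainly as chelated enols. No compound in the route has a stereocentre.

Remark on the design: the quinone is released from a phenol para to a methoxy group by a two-electron oxidant, because a one-electron oxidant such as (NH4)2Ce(NO3)6 (tetravalent cerium) is known to attack the central carbon of 1,3-diketones. The phenol costs no step, since AlCl3 removes the methyl group ortho to the ketone during the acylation.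

**Step 1**
Reactants: 1 1,2,3,4-tetramethoxybenzene; 2 acetyl chloride
Product: 4 1-(2-hydroxy-3,4,5-trimethoxyphenyl)ethanone, via 2,3,4,5-tetramethoxyacetophenone 3 (not isolated)
Conditions: AcCl (1.2 equiv), AlCl3 (2.2 equiv), CH2Cl2, 0 °C then 40 °C; ice/aq. HCl
Reagents that add atoms: none
Why: Friedel–Crafts acylation at one of the two equivalent free positions of 1 gives ketone 3, whose AlCl3-chelated carbonyl then directs cleavage of the ortho (O5) methyl ether only, the known chelation-controlled ortho-demethylation of o-methoxyaryl ketones, so the phenol para to the O8 methoxy group should be obtained in the same flask.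

**Step 2**
Reactants: 4 1-(2-hydroxy-3,4,5-trimethoxyphenyl)ethanone; 5 methyl 3,4,5-trimethoxybenzoate
Product: 6 1-(2-hydroxy-3,4,5-trimethoxyphenyl)-3-(3,4,5-trimethoxyphenyl)propane-1,3-dione
Conditions: LiN(SiMe3)2 (3.5 equiv), THF, −78 °C to rt; cold 1 M HCl
Reagents that add atoms: none
Why: Crossed Claisen condensation of the phenoxide–enolate dianion of 4 with a non-enolizable aryl ester, driven by deprotonation of the diketone product, is a standard route to o-hydroxydibenzoylmethanes, and the cold dilute acid quench should not cause cyclodehydration.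

**Step 3**
Reactants: 6 1-(2-hydroxy-3,4,5-trimethoxyphenyl)-3-(3,4,5-trimethoxyphenyl)propane-1,3-dione
Product: 7 2-[3-oxo-3-(3,4,5-trimethoxyphenyl)propanoyl]-5,6-dimethoxy-1,4-benzoquinone
Conditions: PhI(OAc)2 (1.05 equiv), MeCN/H2O 3:1, 0 °C, short reaction time; extraction, water wash, used crude at once
Reagents that add atoms: water, O
Why: Oxidative demethylation of a para-methoxyphenol by PhI(OAc)2 (trivalent iodine) proceeds by ligand exchange at the O5 phenol, addition of water at C8 para to it and loss of methanol from the hemiketal, a two-electron pathway that should leave the 1,3-diketone and ring B untouched at 0 °C.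

**Step 4**
Reactants: 7 2-[3-oxo-3-(3,4,5-trimethoxyphenyl)propanoyl]-5,6-dimethoxy-1,4-benzoquinone
Product: 8 5,8-dihydroxy-6,7-dimethoxy-2-(3,4,5-trimethoxyphenyl)-4H-chromen-4-one (5,8-dihydroxy-6,7,3',4',5'-pentamethoxyflavone)
Conditions: Et3N (0.1 equiv), degassed CH2Cl2 (0.01 M), 0 °C to rt, Ar
Reagents that add atoms: none
Why: Proposed new method: Et3N converts the 1,3-diketone of 7 into its enolate, whose oxygen on C2 adds to C8a of the quinone, the ring-A carbon that is β to both C5=O and C4=O, and loss of the C8a proton from the adduct then aromatizes ring A to the 5,8-hydroquinone, so the step is an isomerization that needs no added oxidant or reductant. The closest known reactions are the conjugate addition of oxygen and nitrogen nucleophiles to C3 of 2-acyl-1,4-benzoquinones and the closure of 2-(2-hydroxyaroyl)-1,4-benzoquinones to 1,4-dioxygenated xanthones; the enol oxygen of a 1,3-diketone has not been used as the nucleophile, and that is the extension proposed here. Ring C closes in a 6-endo-trig oxa-Michael mode, O1 onto C8a with the C4a=C8a bond inside the new ring. No stereocentre is created, because C8a becomes aromatic. Site selectivity is secured by the substrate: C8a is the only hydrogen-bearing quinone carbon and is doubly activated, C6 and C7 are deactivated vinylogous ester carbons, attack through C3 would need a four-membered ring, and reversible hemiketal formation at C5 is drained by the irreversible aromatization. High dilution and exclusion of air should suppress intermolecular C-alkylation by the diketone carbon and redox exchange between 8 and unreacted 7.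

**Step 5**
Reactants: 8 5,8-dihydroxy-6,7-dimethoxy-2-(3,4,5-trimethoxyphenyl)-4H-chromen-4-one
Product: 9 8-benzyloxy-5-hydroxy-6,7-dimethoxy-2-(3,4,5-trimethoxyphenyl)-4H-chromen-4-one
Conditions: BnBr (1.05 equiv), K2CO3 (1.1 equiv), degassed DMF, rt, Ar
Reagents that add atoms: benzyl bromide, BrCc1ccccc1
Why: Williamson etherification under mild base should take place at O8 only, because the 8-OH is the only free phenol whereas the 5-OH is held in a hydrogen bond to C4=O and is far less readily deprotonated and alkylated; air is excluded because 8 is a hydroquinone.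

**Step 6**
Reactants: 9 8-benzyloxy-5-hydroxy-6,7-dimethoxy-2-(3,4,5-trimethoxyphenyl)-4H-chromen-4-one
Product: 10 8-benzyloxy-5,6,7-trimethoxy-2-(3,4,5-trimethoxyphenyl)-4H-chromen-4-one
Conditions: Me2SO4 (5 equiv), K2CO3 (5 equiv), acetone, reflux
Reagents that add atoms: dimethyl sulfate, COS(=O)(=O)OC
Why: O-Methylation with excess Me2SO4 and K2CO3 at reflux overcomes the chelation of the 5-OH, a standard operation for 5-hydroxyflavones, and the benzyl ether and the pyranone ring are stable to these conditions.

**Step 7**
Reactants: 10 8-benzyloxy-5,6,7-trimethoxy-2-(3,4,5-trimethoxyphenyl)-4H-chromen-4-one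
Product: 11 8-hydroxy-5,6,7-trimethoxy-2-(3,4,5-trimethoxyphenyl)-4H-chromen-4-one (8-hydroxy-5,6,7,3',4',5'-hexamethoxyflavone, the target)
Conditions: H2 (1 atm), 10% Pd/C, EtOAc/MeOH, rt, stopped after uptake of one equivalent
Reagents that add atoms: none
Why: Catalytic hydrogenolysis of the benzyl aryl ether over Pd/C frees the 8-OH, while the C2=C3 bond, part of an aryl-conjugated vinylogous ester, is reduced far more slowly and the methyl ethers are inert.

**Compound list**
1 | 1,2,3,4-tetramethoxybenzene | COc1ccc(OC)c(OC)c1OC | starting material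
2 | acetyl chloride | CC(=O)Cl | starting material
3 | 1-(2,3,4,5-tetramethoxyphenyl)ethanone (2,3,4,5-tetramethoxyacetophenone) | CC(=O)c1cc(OC)c(OC)c(OC)c1OC | intermediate (not isolated)
4 | 1-(2-hydroxy-3,4,5-trimethoxyphenyl)ethanone | CC(=O)c1cc(OC)c(OC)c(OC)c1O | intermediate
5 | methyl 3,4,5-trimethoxybenzoate | COC(=O)c1cc(OC)c(OC)c(OC)c1 | starting material
6 | 1-(2-hydroxy-3,4,5-trimethoxyphenyl)-3-(3,4,5-trimethoxyphenyl)propane-1,3-dione | O=C(CC(=O)c1cc(OC)c(OC)c(OC)c1)c1cc(OC)c(OC)c(OC)c1O | intermediate
7 | 2-[3-oxo-3-(3,4,5-trimethoxyphenyl)propanoyl]-5,6-dimethoxy-1,4-benzoquinone | O=C1C=C(C(=O)CC(=O)c2cc(OC)c(OC)c(OC)c2)C(=O)C(OC)=C1OC | intermediate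
8 | 5,8-dihydroxy-6,7-dimethoxy-2-(3,4,5-trimethoxyphenyl)-4H-chromen-4-one | COc1cc(-c2cc(=O)c3c(O)c(OC)c(OC)c(O)c3o2)cc(OC)c1OC | intermediate
9 | 8-benzyloxy-5-hydroxy-6,7-dimethoxy-2-(3,4,5-trimethoxyphenyl)-4H-chromen-4-one | COc1cc(-c2cc(=O)c3c(O)c(OC)c(OC)c(OCc4ccccc4)c3o2)cc(OC)c1OC | intermediate
10 | 8-benzyloxy-5,6,7-trimethoxy-2-(3,4,5-trimethoxyphenyl)-4H-chromen-4-one | COc1cc(-c2cc(=O)c3c(OC)c(OC)c(OC)c(OCc4ccccc4)c3o2)cc(OC)c1OC | intermediate
11 | 8-hydroxy-5,6,7-trimethoxy-2-(3,4,5-trimethoxyphenyl)-4H-chromen-4-one | COc1cc(-c2cc(=O)c3c(OC)c(OC)c(OC)c(O)c3o2)cc(OC)c1OC | target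

**Step count.** Total: 7 steps. Longest linear sequence: 7 steps (1 to 11).

**Steps most likely to fail**

First, step 4, the proposed ring closure. The diketone carbon of one molecule may add to C8a of another quinone instead of the intramolecular oxygen closure. The hydroquinone product may also be oxidized by unreacted quinone, which strands material as the reduced, non-cyclizing form of 7; a wash with aqueous Na2S2O4 would return any flavonequinone to 8. The fallback uses known reactions only, sets out from 5 and comes back at 8. Claisen condensation of 5 with purchased 1-(6-hydroxy-2,3,4-trimethoxyphenyl)ethanone F1 (LiN(SiMe3)2, THF) would give 1-(6-hydroxy-2,3,4-trimethoxyphenyl)-3-(3,4,5-trimethoxyphenyl)propane-1,3-dione F2. Acid cyclodehydration (H2SO4, AcOH, 100 °C) would give 5,6,7-trimethoxy-2-(3,4,5-trimethoxyphenyl)-4H-chromen-4-one F3. BCl3 (CH2Cl2, 0 °C) would cleave only the O5 methyl ether peri to the carbonyl and give 5-hydroxy-6,7-dimethoxy-2-(3,4,5-trimethoxyphenyl)-4H-chromen-4-one F4. Elbs persulfate oxidation (K2S2O8, aqueous KOH, pyridine, rt) would then oxygenate C8, para to the 5-phenoxide, through potassium 5-hydroxy-6,7-dimethoxy-4-oxo-2-(3,4,5-trimethoxyphenyl)-4H-chromen-8-yl sulfate F5, whose hydrolysis (aqueous HCl, Na2SO3, heat) gives 8.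

Second, step 3, the unmasking of the quinone next to a free diketone. The oxidant may attack the central diketone carbon, water may add to C8a of the fresh acylquinone, or the ring may close in the flask and the hydroquinone be oxidized further. The fallback sets out from 4 and comes back at 7; it moves the demanding oxidation in front of the diketone. PhI(OAc)2 in aqueous MeCN would convert 4 into 2-acetyl-5,6-dimethoxy-1,4-benzoquinone F6, and aqueous Na2S2O4 would reduce it to 1-(2,5-dihydroxy-3,4-dimethoxyphenyl)ethanone F7. Claisen condensation with 5 (LiN(SiMe3)2, 4.5 equiv, THF, Ar) would give 1-(2,5-dihydroxy-3,4-dimethoxyphenyl)-3-(3,4,5-trimethoxyphenyl)propane-1,3-dione F8. Anhydrous Ag2O with MgSO4 in Et2O, which oxidizes hydroquinones but should spare a diketone, would then give 7 in the absence of water.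

Third, step 5, the selective benzylation. Site selectivity may be lost through partial alkylation at O5, or the hydroquinone may be oxidized by air under base. The fallback sets out from 8 and comes back at 9. Exhaustive benzylation (excess BnBr, K2CO3, DMF, 70 °C, Ar) would give 5,8-bis(benzyloxy)-6,7-dimethoxy-2-(3,4,5-trimethoxyphenyl)-4H-chromen-4-one F9. Chelation-controlled cleavage with MgBr2·OEt2 (toluene/Et2O, reflux) would then remove only the benzyl ether peri to C4=O and give 9.

**Further compounds**
F1 | step 4 | 1-(6-hydroxy-2,3,4-trimethoxyphenyl)ethanone (purchased) | CC(=O)c1c(O)cc(OC)c(OC)c1OC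
F2 | step 4 | 1-(6-hydroxy-2,3,4-trimethoxyphenyl)-3-(3,4,5-trimethoxyphenyl)propane-1,3-dione | O=C(CC(=O)c1cc(OC)c(OC)c(OC)c1)c1c(O)cc(OC)c(OC)c1OC
F3 | step 4 | 5,6,7-trimethoxy-2-(3,4,5-trimethoxyphenyl)-4H-chromen-4-one | COc1cc(-c2cc(=O)c3c(OC)c(OC)c(OC)cc3o2)cc(OC)c1OC
F4 | step 4 | 5-hydroxy-6,7-dimethoxy-2-(3,4,5-trimethoxyphenyl)-4H-chromen-4-one | COc1cc(-c2cc(=O)c3c(O)c(OC)c(OC)cc3o2)cc(OC)c1OC
F5 | step 4 | potassium 5-hydroxy-6,7-dimethoxy-4-oxo-2-(3,4,5-trimethoxyphenyl)-4H-chromen-8-yl sulfate | COc1cc(-c2cc(=O)c3c(O)c(OC)c(OC)c(OS(=O)(=O)[O-])c3o2)cc(OC)c1OC.[K+]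
F6 | step 3 | 2-acetyl-5,6-dimethoxy-1,4-benzoquinone | CC(=O)C1=CC(=O)C(OC)=C(OC)C1=O
F7 | step 3 | 1-(2,5-dihydroxy-3,4-dimethoxyphenyl)ethanone | CC(=O)c1cc(O)c(OC)c(OC)c1O
F8 | step 3 | 1-(2,5-dihydroxy-3,4-dimethoxyphenyl)-3-(3,4,5-trimethoxyphenyl)propane-1,3-dione | O=C(CC(=O)c1cc(OC)c(OC)c(OC)c1)c1cc(O)c(OC)c(OC)c1O
F9 | step 5 | 5,8-bis(benzyloxy)-6,7-dimethoxy-2-(3,4,5-trimethoxyphenyl)-4H-chromen-4-one | COc1cc(-c2cc(=O)c3c(OCc4ccccc4)c(OC)c(OC)c(OCc4ccccc4)c3o2)cc(OC)c1OC
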